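**Retrosynthetic overview**
- The plan rests on ring A of the chroman: the acyl carbon on C6 lies between the C5 and C7 oxygens. They hinder carbonyl-type bond formation there and would close a free enone to a flavanone, but they also make a C6 nitrile oxide persistent.
- The enone is traced back to a β-hydroxy ketone and then to a 3-aryl-5-aryl isoxazoline, made by [3+2] cycloaddition of the C6 nitrile oxide with 4-acetoxystyrene (carbonyl C–Cα and O–Cβ bonds).
- The nitrile oxide comes from the oxime of the C6 aldehyde, installed by directed metalation of C6–H between the two MOM ethers.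
- The dihydropyran ring (O1–C2 bond) comes from 6-endo opening of an (R)-epoxide made by Shi epoxidation of prenylated tris-MOM phloroglucinol; this sets C3.
- Ring order: arene (bought), then the dihydropyran ring, then the temporary isoxazoline ring, which is opened again.

Key step: step 8

Remark: chroman numbering is used throughout (O1, C2 gem-dimethyl, C3 carbinol, C4 methylene, C4a to C8a arene); the only stereocentre of the target, C3, is (R).

**Step 1**
Reactants: 1 phloroglucinol
Product: 2 1,3,5-tris(methoxymethoxy)benzene
Conditions: MOMCl, iPr2NEt, DMF, 0 °C to rt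
Reagents that add atoms: chloromethyl methyl ether, COCCl
Why: O-alkylation of the three phenols (MOM protection) with an amine base keeps C-alkylation of the phloroglucinol nucleus low and installs the ortho-directing groups needed later.

**Step 2**
Reactants: 2 1,3,5-tris(methoxymethoxy)benzene; 3 prenyl bromide
Product: 5 1,3,5-tris(methoxymethoxy)-2-(3-methylbut-2-en-1-yl)benzene, via aryllithium 4 (not isolated)
Conditions: n-BuLi, THF, 0 °C; then CuI (10 mol%), 3, −78 °C to rt
Reagents that add atoms: none
Why: Directed ortho-metalation between two MOM ethers (all three ring positions are equivalent) gives a chelated aryllithium that is allylated by prenyl bromide, with CuI catalysis favouring direct over allyl-transposed substitution.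

**Step 3**
Reactants: 5 1,3,5-tris(methoxymethoxy)-2-(3-methylbut-2-en-1-yl)benzene
Product: 6 (R)-2,2-dimethyl-3-[2,4,6-tris(methoxymethoxy)benzyl]oxirane
Conditions: D-fructose-derived Shi ketone (1,2:4,5-di-O-isopropylidene-β-D-erythro-2,3-hexodiulo-2,6-pyranose, 30 mol%), KHSO5 (as 2KHSO5·KHSO4·K2SO4), K2CO3, Bu4NHSO4, Na2B4O7 buffer, MeCN/CH2(OMe)2/H2O, 0 °C
Reagents that add atoms: potassium peroxymonosulfate, [K+].[O-]S(=O)(=O)OO
Why: Shi asymmetric epoxidation, in which the chiral dioxirane transfers oxygen to the trisubstituted alkene through a spiro transition state; the D-fructose ketone should give the (R) configuration at the epoxide CH, and the basic medium leaves the MOM ethers untouched.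

**Step 4**
Reactants: 6 (R)-2,2-dimethyl-3-[2,4,6-tris(methoxymethoxy)benzyl]oxirane
Product: 7 (R)-5,7-bis(methoxymethoxy)-2,2-dimethylchroman-3-ol
Conditions: (±)-camphor-10-sulfonic acid (10 mol%), water-saturated CH2Cl2, 0 °C
Reagents that add atoms: none
Why: Acid-catalysed 6-endo epoxide opening at the tertiary carbon by the ortho aryl MOM ether oxygen, whose oxonium ion loses the methoxymethyl cation to water; the C–O bond at the epoxide CH is never broken, so C3 keeps the (R) configuration, and the two other MOM ethers should survive catalytic acid at 0 °C.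

**Step 5**
Reactants: 7 (R)-5,7-bis(methoxymethoxy)-2,2-dimethylchroman-3-ol
Product: 8 (R)-3-(tert-butyldimethylsilyloxy)-5,7-bis(methoxymethoxy)-2,2-dimethylchroman
Conditions: TBSCl, imidazole, DMAP (cat.), DMF, 40 °C
Reagents that add atoms: tert-butyldimethylsilyl chloride, CC(C)(C)[Si](C)(C)Cl
Why: Standard silylation of the secondary alcohol under neutral to basic conditions, which removes the acidic proton before the metalation and does not touch the aryl MOM ethers.

**Step 6**
Reactants: 8 (R)-3-(tert-butyldimethylsilyloxy)-5,7-bis(methoxymethoxy)-2,2-dimethylchroman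
Product: 10 (R)-3-(tert-butyldimethylsilyloxy)-5,7-bis(methoxymethoxy)-2,2-dimethylchroman-6-carbaldehyde, via C6 aryllithium 9 (not isolated)
Conditions: n-BuLi, THF, 0 °C; DMF, −78 °C to 0 °C; aq. NH4Cl
Reagents that add atoms: N,N-dimethylformamide, CN(C)C=O
Why: Directed ortho-metalation followed by formylation with DMF; C6–H lies between two chelating MOM ethers, whereas C8–H has one MOM ether and the weakly coordinating ring oxygen, so lithiation is expected at C6.

**Step 7**
Reactants: 10 (R)-3-(tert-butyldimethylsilyloxy)-5,7-bis(methoxymethoxy)-2,2-dimethylchroman-6-carbaldehyde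
Product: 11 (E)-oxime of aldehyde 10
Conditions: NH2OH·HCl, pyridine, EtOH, 50 °C
Reagents that add atoms: hydroxylamine hydrochloride, NO.Cl
Why: Oxime condensation, which still proceeds on di-ortho-substituted benzaldehydes on gentle warming, in a pyridine-buffered medium that is safe for MOM and TBS groups.

**Step 8**
Reactants: 11 (E)-oxime of aldehyde 10; 12 4-acetoxystyrene
Product: 14 3-[(R)-3-(tert-butyldimethylsilyloxy)-5,7-bis(methoxymethoxy)-2,2-dimethylchroman-6-yl]-5-(4-acetoxyphenyl)-4,5-dihydroisoxazole (both C5 epimers), via nitrile oxide 13 (not isolated)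
Conditions: PhI(OAc)2 (1.2 equiv), 12 (3 equiv), MeOH/CH2Cl2, 0 °C to 40 °C
Reagents that add atoms: none
Why: PhI(OAc)2 dehydrogenates the aldoxime to nitrile oxide 13, which adds across the vinyl group of 12 in a concerted [3+2] (Huisgen) cycloaddition, forming the dipole carbon–CH2 bond (later carbonyl carbon to C-alpha) and the O–CH(aryl) bond in one event. The closest known reaction is the addition of mesitonitrile oxide or 2,4,6-trimethoxybenzonitrile oxide to styrene, with later reductive opening of the isoxazoline as an aldol equivalent. The five-membered isoxazoline ring is closed by the cycloaddition itself, both new sigma bonds forming suprafacially on the alkene, with no separate cyclisation. The new stereocentre at C5 of the isoxazoline is not controlled, because the remote C3 silyloxy group cannot bias the alkene faces, and both epimers are carried on since this carbon becomes the sp2 beta carbon of the enone. The step needs 5-aryl regioselectivity, secured by the monosubstituted alkene (dipole carbon to the unhindered CH2, oxygen to the benzylic carbon), and it needs cycloaddition to outrun furoxan formation, secured by the C5 and C7 MOM ethers that shield the dipole as in mesityl-type nitrile oxides. A halogen-free oxidant is used so that the electron-rich C8–H position is not halogenated.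

**Step 9**
Reactants: 14 isoxazoline (both C5 epimers)
Product: 16 3-(4-acetoxyphenyl)-3-hydroxy-1-[(R)-3-(tert-butyldimethylsilyloxy)-5,7-bis(methoxymethoxy)-2,2-dimethylchroman-6-yl]propan-1-one (both carbinol epimers), via beta-hydroxy ketimine 15 (not isolated)
Conditions: H2 (1 atm), Raney Ni, B(OH)3, MeOH/H2O 5:1, rt
Reagents that add atoms: water, O
Why: Hydrogenolysis of the weak N–O bond on Raney nickel gives the N–H ketimine, which the boric acid buffered aqueous methanol hydrolyses to the ketone (the standard isoxazoline-to-aldol unmasking); any imine that persists because of the flanking MOM ethers would be hydrolysed in the aqueous acid of step 11.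

**Step 10**
Reactants: 16 beta-hydroxy ketone acetate
Product: 17 3-hydroxy-3-(4-hydroxyphenyl)-1-[(R)-3-(tert-butyldimethylsilyloxy)-5,7-bis(methoxymethoxy)-2,2-dimethylchroman-6-yl]propan-1-one (both carbinol epimers)
Conditions: K2CO3 (0.2 equiv), MeOH, 0 °C
Reagents that add atoms: none
Why: Base-catalysed transesterification of the aryl acetate, fast at 0 °C with catalytic carbonate, so retro-aldol cleavage of the hindered beta-hydroxy ketone should not compete, and MOM and TBS groups are inert.

**Step 11**
Reactants: 17 beta-hydroxy ketone phenol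
Product: 19 (E)-1-[(3R)-3,5,7-trihydroxy-2,2-dimethylchroman-6-yl]-3-(4-hydroxyphenyl)prop-2-en-1-one, via protected chalcone 18 (not isolated)
Conditions: 3 M aq. HCl/MeOH 1:5, 40 °C
Reagents that add atoms: none
Why: Acid ionises the para-hydroxybenzylic alcohol and E1 loss of an alpha proton gives the conjugated E-enone (thermodynamic geometry) while the C5 and C7 oxygens are still blocked, after which acetal methanolysis of the two MOM ethers and acid desilylation release the target; acid-catalysed oxa-Michael closure of the free chalcone is slow at this temperature.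

**Compound list**
1 | phloroglucinol | Oc1cc(O)cc(O)c1 | starting material
2 | 1,3,5-tris(methoxymethoxy)benzene | COCOc1cc(OCOC)cc(OCOC)c1 | intermediate
3 | prenyl bromide | CC(C)=CCBr | starting material
4 | 2,4,6-tris(methoxymethoxy)phenyllithium | [Li]c1c(OCOC)cc(OCOC)cc1OCOC | intermediate
5 | 1,3,5-tris(methoxymethoxy)-2-(3-methylbut-2-en-1-yl)benzene | COCOc1cc(OCOC)c(CC=C(C)C)c(OCOC)c1 | intermediate
6 | (R)-2,2-dimethyl-3-[2,4,6-tris(methoxymethoxy)benzyl]oxirane | CC1(C)O[C@@H]1Cc1c(OCOC)cc(OCOC)cc1OCOC | intermediate
7 | (R)-5,7-bis(methoxymethoxy)-2,2-dimethylchroman-3-ol | CC1(C)Oc2cc(OCOC)cc(OCOC)c2C[C@H]1O | intermediate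
8 | (R)-3-(tert-butyldimethylsilyloxy)-5,7-bis(methoxymethoxy)-2,2-dimethylchroman | CC1(C)Oc2cc(OCOC)cc(OCOC)c2C[C@H]1O[Si](C)(C)C(C)(C)C | intermediate
9 | 6-lithio derivative of 8 | CC1(C)Oc2cc(OCOC)c([Li])c(OCOC)c2C[C@H]1O[Si](C)(C)C(C)(C)C | intermediate
10 | (R)-3-(tert-butyldimethylsilyloxy)-5,7-bis(methoxymethoxy)-2,2-dimethylchroman-6-carbaldehyde | CC1(C)Oc2cc(OCOC)c(C=O)c(OCOC)c2C[C@H]1O[Si](C)(C)C(C)(C)C | intermediate
11 | (E)-oxime of 10 | CC1(C)Oc2cc(OCOC)c(/C=N/O)c(OCOC)c2C[C@H]1O[Si](C)(C)C(C)(C)C | intermediate
12 | 4-acetoxystyrene | C=Cc1ccc(OC(C)=O)cc1 | starting material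
13 | (R)-3-(tert-butyldimethylsilyloxy)-5,7-bis(methoxymethoxy)-2,2-dimethylchroman-6-carbonitrile oxide | CC1(C)Oc2cc(OCOC)c(C#[N+][O-])c(OCOC)c2C[C@H]1O[Si](C)(C)C(C)(C)C | intermediate
14 | 3-(chroman-6-yl)-5-(4-acetoxyphenyl)-4,5-dihydroisoxazole, chroman as in 8, both C5 epimers | CC1(C)Oc2cc(OCOC)c(C3=NOC(c4ccc(OC(C)=O)cc4)C3)c(OCOC)c2C[C@H]1O[Si](C)(C)C(C)(C)C | intermediate
15 | beta-hydroxy N–H ketimine from 14, both carbinol epimers | CC1(C)Oc2cc(OCOC)c(C(=N)CC(O)c3ccc(OC(C)=O)cc3)c(OCOC)c2C[C@H]1O[Si](C)(C)C(C)(C)C | intermediate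
16 | beta-hydroxy ketone, 4-acetoxyphenyl, both carbinol epimers | CC1(C)Oc2cc(OCOC)c(C(=O)CC(O)c3ccc(OC(C)=O)cc3)c(OCOC)c2C[C@H]1O[Si](C)(C)C(C)(C)C | intermediate
17 | beta-hydroxy ketone, 4-hydroxyphenyl, both carbinol epimers | CC1(C)Oc2cc(OCOC)c(C(=O)CC(O)c3ccc(O)cc3)c(OCOC)c2C[C@H]1O[Si](C)(C)C(C)(C)C | intermediate
18 | (E)-chalcone with C5 and C7 MOM ethers and C3 TBS ether | CC1(C)Oc2cc(OCOC)c(C(=O)/C=C/c3ccc(O)cc3)c(OCOC)c2C[C@H]1O[Si](C)(C)C(C)(C)C | intermediate
19 | (E)-1-[(3R)-3,5,7-trihydroxy-2,2-dimethylchroman-6-yl]-3-(4-hydroxyphenyl)prop-2-en-1-one (CNP0300839.1) | CC1(C)Oc2cc(O)c(C(=O)/C=C/c3ccc(O)cc3)c(O)c2C[C@H]1O | target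

**Step count**
Total: 11 steps. Longest linear sequence: 11 steps, from phloroglucinol 1 to 19; prenyl bromide 3 enters in step 2 and 4-acetoxystyrene 12 in step 8.

**Steps most likely to fail**

Step 11. Once the C5 and C7 phenols are free, either may add to the enone or capture the benzylic cation, so part of the material may close to flavanones. The fallback sets out from 17 and accepts this closure. Longer heating in the same acid (60 °C) should drive all material to two regioisomeric flavanones: the linear flavanone closed through the C7 oxygen F1 and the angular flavanone closed through the C5 oxygen F2, each as C2 epimers. Both are then opened by retro-oxa-Michael (E1cB) reaction in 10% aq. KOH at rt under argon, where the chalcone is held as its polyphenolate. Quenching into ice-cold dilute HCl returns the route at 19.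

Step 6. Deprotonation may take place at C8, between the C7 MOM ether and O1, or give a mixture of C6 and C8 metalation. The fallback sets out from 8 and blocks C8 first. Electrophilic bromination with NBS (MeCN, 0 °C) should go to the less hindered C8 and give the 8-bromo chroman F3. Lithium 2,2,6,6-tetramethylpiperidide (THF, −78 °C), an amide base that does not undergo bromine–lithium exchange, then removes the only remaining ring proton at C6. DMF gives the 8-bromo-6-carbaldehyde F4. Formate hydrodebromination (Pd(OAc)2, PPh3, HCO2Na, DMF, 80 °C) returns the route at 10.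

Step 4. The epoxide may open in the 5-exo mode at its CH (a dihydrobenzofuran with inverted centre), rearrange by hydride shift to a ketone, or pass the expelled methoxymethyl group onto the new hydroxyl. The fallback sets out from 1 and builds the pyran ring as a chromene, so the ring size is fixed before C3 is set. Condensation of excess 1 with 3-methylbut-2-enal (pyridine, 110 °C; Knoevenagel condensation then oxa-6π electrocyclisation) gives 2,2-dimethyl-2H-chromene-5,7-diol F5. MOMCl/iPr2NEt gives 5,7-bis(methoxymethoxy)-2,2-dimethyl-2H-chromene F6. Jacobsen epoxidation with (R,R)-N,N'-bis(3,5-di-tert-butylsalicylidene)-1,2-cyclohexanediaminomanganese chloride, NaOCl and 4-phenylpyridine N-oxide (CH2Cl2, 0 °C) should give (3R,4R)-3,4-epoxy-5,7-bis(methoxymethoxy)-2,2-dimethylchroman F7. This labile epoxide is taken without purification into LiAlH4 (THF, 0 °C), where hydride attack at benzylic C4 returns the route at 7.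

**Further compounds**
F1 | step 11 | flavanone closed through the C7 oxygen (linear dihydropyrano-flavanone, C5 hydroxyl free, C2 epimers) | CC1(C)Oc2cc3OC(c4ccc(O)cc4)CC(=O)c3c(O)c2C[C@H]1O
F2 | step 11 | flavanone closed through the C5 oxygen (angular dihydropyrano-flavanone, C7 hydroxyl free, C2 epimers) | CC1(C)Oc2cc(O)c3C(=O)CC(c4ccc(O)cc4)Oc3c2C[C@H]1O
F3 | step 6 | (R)-8-bromo-3-(tert-butyldimethylsilyloxy)-5,7-bis(methoxymethoxy)-2,2-dimethylchroman | CC1(C)Oc2c(Br)c(OCOC)cc(OCOC)c2C[C@H]1O[Si](C)(C)C(C)(C)C
F4 | step 6 | (R)-8-bromo-3-(tert-butyldimethylsilyloxy)-5,7-bis(methoxymethoxy)-2,2-dimethylchroman-6-carbaldehyde | CC1(C)Oc2c(Br)c(OCOC)c(C=O)c(OCOC)c2C[C@H]1O[Si](C)(C)C(C)(C)C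
F5 | step 4 | 2,2-dimethyl-2H-chromene-5,7-diol | CC1(C)C=Cc2c(O)cc(O)cc2O1
F6 | step 4 | 5,7-bis(methoxymethoxy)-2,2-dimethyl-2H-chromene | CC1(C)C=Cc2c(OCOC)cc(OCOC)cc2O1
F7 | step 4 | (3R,4R)-3,4-epoxy-5,7-bis(methoxymethoxy)-2,2-dimethylchroman | CC1(C)Oc2cc(OCOC)cc(OCOC)c2[C@H]3O[C@@H]13
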